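**Plan**
1. Retrosynthesis: each acyl arm hides its two aldehydes as a cis-cyclopentane-1,2-diol, so one ring C–C bond per arm is cut last (glycol cleavage); cutting the two ester C–O bonds then gives the all-trans cyclopentane diol 18 and two copies of acid 6.
2. The core cyclopentane is cut at the two ring bonds that flank its CH(CH3)–CH(O)–CH2 unit: ring CH2 to the carbon carrying the CH(CH2OH)2 arm, and the methyl-bearing carbon to the carbon carrying the acyloxymethyl group.
3. Enabling feature: the oxygenated ring carbon lies between both bond termini, so this unit is a latent 4-bromo-3-oxopentanoate (acidic CH2 as donor, CHBr as acceptor), and the other two ring carbons are the β- and α-carbons of a latent enal whose CHO is the future CH2O–acyl carbon.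
4. Forward: acid 6 from a D-ribose-derived cyclopentenone (steps 1–4); enal 9 and bromo keto ester 13 (steps 5–7); one amine-catalysed Michael/α-alkylation domino closes the core ring (step 8); decarboxylation, reduction, double esterification, acetonide removal and double glycol cleavage finish the route (steps 9–13).
5. Stereochemistry: the core carbon bearing the diol arm from the (R)-diarylprolinol silyl ether; its two neighbours by equilibration to the all-trans ring; the carbinol by (S)-oxazaborolidine control; the arm stereocentre from the chiral-pool acetonide (alkylation anti to the dioxolane); both enal geometries from the (E)-ethylidene groups.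

Key step: step 8

Remark: 1, 7, 10 and 11 are taken as catalogue compounds. Bromo keto ester 13 is used as the racemate; any epimer it leaves at the methyl-bearing ring carbon of 15 is converged by base equilibration in step 9.

**Step 1**
Reactants: 1 (3aR,6aR)-2,2-dimethyl-3a,6a-dihydro-4H-cyclopenta[d][1,3]dioxol-4-one
Product: 2 (3aR,6aR)-2,2-dimethyltetrahydro-4H-cyclopenta[d][1,3]dioxol-4-one
Conditions: H2 (1 atm), 10% Pd/C, EtOAc, rt
Reagents that add atoms: none
Why: Heterogeneous catalytic hydrogenation saturates the enone C=C and leaves the ketone and the acetonide intact; no stereocentre is formed.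

**Step 2**
Reactants: 2 (3aR,6aR)-2,2-dimethyltetrahydro-4H-cyclopenta[d][1,3]dioxol-4-one
Product: 4 methyl 2-[(3aR,5S,6aR)-2,2-dimethyl-4-oxotetrahydro-3aH-cyclopenta[d][1,3]dioxol-5-yl]acetate, via lithium enolate 3 (not isolated)
Conditions: LiN(i-Pr)2 (1.1 equiv), THF, −78 °C; then BrCH2CO2Me, −78 to −20 °C
Reagents that add atoms: methyl bromoacetate COC(=O)CBr
Why: Kinetic deprotonation at the CH2 α-carbon and SN2 alkylation of the lithium enolate (ketone α-alkylation) on the convex face of the cis-fused bicycle, anti to the dioxolane, should set C5 as S, which is also the thermodynamically preferred exo epimer.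

**Step 3**
Reactants: 4 methyl 2-[(3aR,5S,6aR)-2,2-dimethyl-4-oxotetrahydro-3aH-cyclopenta[d][1,3]dioxol-5-yl]acetate
Product: 5 methyl 2-[(3aS,5S,6aR)-4-[(E)-ethylidene]-2,2-dimethyltetrahydro-3aH-cyclopenta[d][1,3]dioxol-5-yl]acetate
Conditions: EtPPh3Br (1.5 equiv), KOt-Bu (1.4 equiv), THF, 0 °C to rt
Reagents that add atoms: ethyltriphenylphosphonium bromide CC[P+](c1ccccc1)(c1ccccc1)c1ccccc1.[Br-]
Why: Wittig olefination of the ketone with the non-stabilised ethylidene ylide; the ylide methyl group is expected to settle syn to C5 and away from the ring-fusion carbon, whose C–O bond is held near the alkene plane by the dioxolane (allylic 1,3-strain), which is the E geometry.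

**Step 4**
Reactants: 5 methyl 2-[(3aS,5S,6aR)-4-[(E)-ethylidene]-2,2-dimethyltetrahydro-3aH-cyclopenta[d][1,3]dioxol-5-yl]acetate
Product: 6 2-[(3aS,5S,6aR)-4-[(E)-ethylidene]-2,2-dimethyltetrahydro-3aH-cyclopenta[d][1,3]dioxol-5-yl]acetic acid
Conditions: LiOH·H2O (2 equiv), THF/H2O (3:1), rt; then 1 M HCl to pH 4, 0 °C
Reagents that add atoms: lithium hydroxide [Li+].[OH-]
Why: Ester saponification; the acetonide and the alkene are stable to base, and the stereocentre, β to the carboxyl group, cannot epimerise.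

**Step 5**
Reactants: 7 (2,2-dimethyl-1,3-dioxan-5-yl)methanol
Product: 8 2,2-dimethyl-1,3-dioxane-5-carbaldehyde
Conditions: TEMPO (10 mol%), PhI(OAc)2 (1.1 equiv), CH2Cl2, rt
Reagents that add atoms: none
Why: Oxoammonium (TEMPO) oxidation of the primary alcohol stops at the aldehyde and, being non-basic, should avoid β-elimination of the ring oxygen.

**Step 6**
Reactants: 8 2,2-dimethyl-1,3-dioxane-5-carbaldehyde
Product: 9 (2E)-3-(2,2-dimethyl-1,3-dioxan-5-yl)prop-2-enal
Conditions: Ph3P=CHCHO (1.1 equiv), toluene, 80 °C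
Reagents that add atoms: (triphenylphosphoranylidene)acetaldehyde O=CC=P(c1ccccc1)(c1ccccc1)c1ccccc1
Why: Wittig reaction with the stabilised formylmethylene ylide gives the two-carbon-extended enal with E geometry, and the less electrophilic product should resist a second homologation.

**Step 7**
Reactants: 10 Meldrum's acid (2,2-dimethyl-1,3-dioxane-4,6-dione); 11 2-bromopropanoyl chloride (racemic)
Product: 13 allyl 4-bromo-3-oxopentanoate (racemic), via acyl Meldrum's acid 12 (not isolated)
Conditions: pyridine (2 equiv), CH2Cl2, 0 °C to rt; then allyl alcohol (3 equiv), toluene, 80 °C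
Reagents that add atoms: allyl alcohol C=CCO
Why: C-Acylation of Meldrum's acid followed by thermal alcoholysis with loss of acetone and CO2 is the standard acyl Meldrum's acid route to β-keto esters and leaves the α-bromide and the allyl group untouched; no stereocentre is controlled.

**Step 8**
Reactants: 9 (2E)-3-(2,2-dimethyl-1,3-dioxan-5-yl)prop-2-enal; 13 allyl 4-bromo-3-oxopentanoate (racemic)
Product: 15 allyl (1R,3R,4S,5S)-5-(2,2-dimethyl-1,3-dioxan-5-yl)-4-formyl-3-methyl-2-oxocyclopentane-1-carboxylate, via enamine Michael adduct 14 (not isolated)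
Conditions: (R)-2-[diphenyl(trimethylsilyloxy)methyl]pyrrolidine (20 mol%), K2CO3 (1.2 equiv), CHCl3, 0 °C to rt
Reagents that add atoms: none
Why: The secondary amine condenses with 9 to an (E)-iminium ion, the 1,3-dicarbonyl CH2 of 13 adds to its β-carbon (Michael addition), and the enamine 14 so formed displaces the secondary α-keto bromide with its α-carbon, after which hydrolysis returns the catalyst. The closest known reaction type is the amine-catalysed domino Michael/α-alkylation of enals with 4-bromoacetoacetates to 2-oxocyclopentanecarboxylates, used here with the 4-methyl homologue. The only ring closed is the cyclopentanone, by 5-exo-tet SN2 attack of the enamine carbon. C5 is set by the catalyst, whose CPh2OSiMe3 group shields one face of the iminium ion so that the (R)-amine should give the 5S centre; C4 is set in the ring closure anti to the C5 substituent and can equilibrate through the enamine; C3 arises by inversion at the bromide carbon and C1 is enolisable, so both are left to the all-trans thermodynamic preference, completed in step 9. The step needs C-alkylation over O- or N-alkylation and Michael addition through the CH2 between the two carbonyls; the much higher acidity of that CH2, the soft enamine carbon and the favourable 5-exo-tet geometry should secure this, while K2CO3 only takes up HBr.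

**Step 9**
Reactants: 15 allyl (1R,3R,4S,5S)-5-(2,2-dimethyl-1,3-dioxan-5-yl)-4-formyl-3-methyl-2-oxocyclopentane-1-carboxylate
Product: 17 (1S,2R,5S)-5-(2,2-dimethyl-1,3-dioxan-5-yl)-2-methyl-3-oxocyclopentane-1-carbaldehyde, via β-keto acid 16 (not isolated)
Conditions: Pd(OAc)2 (5 mol%), PPh3 (20 mol%), HCO2H (2 equiv), Et3N (3 equiv), THF, rt to 40 °C; then DBU (0.2 equiv), rt
Reagents that add atoms: none
Why: Palladium-catalysed deallylation with formate as hydride donor (Tsuji conditions) frees the β-keto acid, which decarboxylates under near-neutral conditions that spare the aldehyde and the acetonide, and DBU then equilibrates the two enolisable centres (C1 and C2) to the ketone aldehyde in which every vicinal pair of substituents is trans.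

**Step 10**
Reactants: 17 (1S,2R,5S)-5-(2,2-dimethyl-1,3-dioxan-5-yl)-2-methyl-3-oxocyclopentane-1-carbaldehyde
Product: 18 (1R,2R,3S,4R)-4-(2,2-dimethyl-1,3-dioxan-5-yl)-3-(hydroxymethyl)-2-methylcyclopentan-1-ol
Conditions: (S)-2-methyl-CBS-oxazaborolidine (0.3 equiv), BH3·SMe2 (2.5 equiv), THF, −20 °C; then MeOH
Reagents that add atoms: none
Why: Corey–Bakshi–Shibata reduction: borane reduces the aldehyde and, under control of the (S)-oxazaborolidine (larger α-branch CH(CH3) versus CH2), should deliver hydride to the ketone face syn to the methyl group, which sets the carbinol as R, trans to the methyl group, in line with the usual preference of small hydrides for trans-2-alkylcyclopentanols.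

**Step 11**
Reactants: 18 (1R,2R,3S,4R)-4-(2,2-dimethyl-1,3-dioxan-5-yl)-3-(hydroxymethyl)-2-methylcyclopentan-1-ol; 6 2-[(3aS,5S,6aR)-4-[(E)-ethylidene]-2,2-dimethyltetrahydro-3aH-cyclopenta[d][1,3]dioxol-5-yl]acetic acid (2.4 equiv)
Product: 19 [(1S,2R,3R,5R)-5-(2,2-dimethyl-1,3-dioxan-5-yl)-2-methyl-3-{2-[(3aS,5S,6aR)-4-[(E)-ethylidene]-2,2-dimethyltetrahydro-3aH-cyclopenta[d][1,3]dioxol-5-yl]acetoxy}cyclopentyl]methyl 2-[(3aS,5S,6aR)-4-[(E)-ethylidene]-2,2-dimethyltetrahydro-3aH-cyclopenta[d][1,3]dioxol-5-yl]acetate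
Conditions: DCC (2.5 equiv), DMAP (0.3 equiv), CH2Cl2, 0 °C to rt
Reagents that add atoms: none
Why: Steglich esterification (carbodiimide activation with acyl transfer by DMAP) should acylate the primary and the secondary hydroxyl with the same unhindered acetic acid arm; no stereocentre is touched.

**Step 12**
Reactants: 19 the tris-acetonide diester
Product: 20 [(1S,2R,3R,5R)-5-(1,3-dihydroxypropan-2-yl)-3-{2-[(1S,2E,3S,4R)-2-ethylidene-3,4-dihydroxycyclopentyl]acetoxy}-2-methylcyclopentyl]methyl 2-[(1S,2E,3S,4R)-2-ethylidene-3,4-dihydroxycyclopentyl]acetate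
Conditions: 1 M aq. HCl/THF (1:3), rt
Reagents that add atoms: none
Why: Acid-catalysed hydrolysis of the three isopropylidene acetals (one 1,3-dioxane, two cis-fused dioxolanes) should release all six hydroxyl groups, while the two esters and the trisubstituted alkenes are inert to dilute acid at room temperature.

**Step 13**
Reactants: 20 the hexahydroxy diester
Product: 21 [(1S,2R,3R,5R)-5-(1,3-dihydroxypropan-2-yl)-3-{[(3S,4E)-4-formyl-3-(2-oxoethyl)hex-4-enoyl]oxy}-2-methylcyclopentyl]methyl (3S,4E)-4-formyl-3-(2-oxoethyl)hex-4-enoate (the target)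
Conditions: NaIO4 (2.5 equiv), THF/H2O (2:1), 0 °C to rt
Reagents that add atoms: none
Why: Periodate glycol cleavage (Malaprade reaction) should open both cis-cyclopentane-1,2-diols through cyclic periodate esters to give, in each arm, the conjugated (E)-enal and the 2-oxoethyl group, whereas the 1,3-diol of the core cannot form such an ester and the arm stereocentres, β to the ester and the new saturated aldehyde, are not touched.

**Compound list**
1 | (3aR,6aR)-2,2-dimethyl-3a,6a-dihydro-4H-cyclopenta[d][1,3]dioxol-4-one | O=C1C=C[C@H]2OC(C)(C)O[C@@H]12 | starting material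
2 | (3aR,6aR)-2,2-dimethyltetrahydro-4H-cyclopenta[d][1,3]dioxol-4-one | O=C1CC[C@H]2OC(C)(C)O[C@@H]12 | intermediate
3 | lithium (3aR,6aR)-2,2-dimethyl-6,6a-dihydro-3aH-cyclopenta[d][1,3]dioxol-4-olate (lithium enolate) | [Li+].[O-]C1=CC[C@H]2OC(C)(C)O[C@@H]12 | intermediate (not isolated)
4 | methyl 2-[(3aR,5S,6aR)-2,2-dimethyl-4-oxotetrahydro-3aH-cyclopenta[d][1,3]dioxol-5-yl]acetate | O=C1[C@H](CC(=O)OC)C[C@H]2OC(C)(C)O[C@@H]12 | intermediate
5 | methyl 2-[(3aS,5S,6aR)-4-[(E)-ethylidene]-2,2-dimethyltetrahydro-3aH-cyclopenta[d][1,3]dioxol-5-yl]acetate | C/C=C1\[C@H](CC(=O)OC)C[C@H]2OC(C)(C)O[C@@H]12 | intermediate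
6 | 2-[(3aS,5S,6aR)-4-[(E)-ethylidene]-2,2-dimethyltetrahydro-3aH-cyclopenta[d][1,3]dioxol-5-yl]acetic acid | C/C=C1\[C@H](CC(=O)O)C[C@H]2OC(C)(C)O[C@@H]12 | intermediate
7 | (2,2-dimethyl-1,3-dioxan-5-yl)methanol | CC1(C)OCC(CO)CO1 | starting material
8 | 2,2-dimethyl-1,3-dioxane-5-carbaldehyde | CC1(C)OCC(C=O)CO1 | intermediate
9 | (2E)-3-(2,2-dimethyl-1,3-dioxan-5-yl)prop-2-enal | O=C/C=C/C1COC(C)(C)OC1 | intermediate
10 | Meldrum's acid (2,2-dimethyl-1,3-dioxane-4,6-dione) | CC1(C)OC(=O)CC(=O)O1 | starting material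
11 | 2-bromopropanoyl chloride (racemic) | CC(Br)C(=O)Cl | starting material
12 | 5-(2-bromo-1-hydroxypropylidene)-2,2-dimethyl-1,3-dioxane-4,6-dione (acyl Meldrum's acid) | CC(Br)C(O)=C1C(=O)OC(C)(C)OC1=O | intermediate (not isolated)
13 | allyl 4-bromo-3-oxopentanoate (racemic) | C=CCOC(=O)CC(=O)C(C)Br | intermediate
14 | allyl 4-bromo-2-[(1R,2E)-1-(2,2-dimethyl-1,3-dioxan-5-yl)-3-[(2R)-2-[diphenyl(trimethylsilyloxy)methyl]pyrrolidin-1-yl]prop-2-en-1-yl]-3-oxopentanoate (enamine Michael adduct; mixture at the two unset carbons) | C=CCOC(=O)C(C(=O)C(C)Br)[C@H](/C=C/N1CCC[C@@H]1C(O[Si](C)(C)C)(c1ccccc1)c1ccccc1)C1COC(C)(C)OC1 | intermediate (not isolated)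
15 | allyl (1R,3R,4S,5S)-5-(2,2-dimethyl-1,3-dioxan-5-yl)-4-formyl-3-methyl-2-oxocyclopentane-1-carboxylate (drawn as the all-trans epimer; C1 is enolisable) | O=C[C@@H]1[C@@H](C)C(=O)[C@H](C(=O)OCC=C)[C@H]1C2COC(C)(C)OC2 | intermediate
16 | (1R,3R,4S,5S)-5-(2,2-dimethyl-1,3-dioxan-5-yl)-4-formyl-3-methyl-2-oxocyclopentane-1-carboxylic acid (β-keto acid) | O=C[C@@H]1[C@@H](C)C(=O)[C@H](C(=O)O)[C@H]1C2COC(C)(C)OC2 | intermediate (not isolated)
17 | (1S,2R,5S)-5-(2,2-dimethyl-1,3-dioxan-5-yl)-2-methyl-3-oxocyclopentane-1-carbaldehyde | O=C[C@@H]1[C@@H](C)C(=O)C[C@H]1C2COC(C)(C)OC2 | intermediate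
18 | (1R,2R,3S,4R)-4-(2,2-dimethyl-1,3-dioxan-5-yl)-3-(hydroxymethyl)-2-methylcyclopentan-1-ol | OC[C@@H]1[C@@H](C)[C@H](O)C[C@H]1C2COC(C)(C)OC2 | intermediate
19 | [(1S,2R,3R,5R)-5-(2,2-dimethyl-1,3-dioxan-5-yl)-2-methyl-3-{2-[(3aS,5S,6aR)-4-[(E)-ethylidene]-2,2-dimethyltetrahydro-3aH-cyclopenta[d][1,3]dioxol-5-yl]acetoxy}cyclopentyl]methyl 2-[(3aS,5S,6aR)-4-[(E)-ethylidene]-2,2-dimethyltetrahydro-3aH-cyclopenta[d][1,3]dioxol-5-yl]acetate | C/C=C1\[C@H](CC(=O)OC[C@@H]3[C@@H](C)[C@H](OC(=O)C[C@@H]4C[C@H]5OC(C)(C)O[C@H]5/C4=C/C)C[C@H]3C6COC(C)(C)OC6)C[C@H]2OC(C)(C)O[C@@H]12 | intermediate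
20 | [(1S,2R,3R,5R)-5-(1,3-dihydroxypropan-2-yl)-3-{2-[(1S,2E,3S,4R)-2-ethylidene-3,4-dihydroxycyclopentyl]acetoxy}-2-methylcyclopentyl]methyl 2-[(1S,2E,3S,4R)-2-ethylidene-3,4-dihydroxycyclopentyl]acetate | C/C=C1\[C@H](CC(=O)OC[C@@H]3[C@@H](C)[C@H](OC(=O)C[C@@H]4C[C@@H](O)[C@@H](O)/C4=C/C)C[C@H]3C(CO)CO)C[C@@H](O)[C@H]1O | intermediate
21 | [(1S,2R,3R,5R)-5-(1,3-dihydroxypropan-2-yl)-3-{[(3S,4E)-4-formyl-3-(2-oxoethyl)hex-4-enoyl]oxy}-2-methylcyclopentyl]methyl (3S,4E)-4-formyl-3-(2-oxoethyl)hex-4-enoate | C/C=C(/C=O)[C@@H](CC=O)CC(=O)OC[C@@H]1[C@@H](C)[C@H](OC(=O)C[C@H](CC=O)/C(C=O)=C\C)C[C@H]1C(CO)CO | target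

**Step count**
Total: 13 steps. Longest linear sequence: 8 steps (steps 5, 6, 8, 9, 10, 11, 12, 13); the acid branch (steps 1–4) and the bromo keto ester (step 7) join it at steps 11 and 8.

**Steps most likely to fail**

1. Step 8. The ring-closing alkylation at the secondary bromide may lag behind the Michael addition, so that acyclic adducts, O-alkylation or alkylation of the catalyst nitrogen take over. Fallback, setting out from 9 and returning at 18: the same amine-catalysed domino reaction is run with commercial ethyl 4-bromo-3-oxobutanoate (primary bromide, the closest precedent) to give ethyl (1R,4R,5S)-5-(2,2-dimethyl-1,3-dioxan-5-yl)-4-formyl-2-oxocyclopentane-1-carboxylate F1. The aldehyde alone is reduced (NaBH4, MeOH/CH2Cl2, −78 °C) to ethyl (1R,4R,5R)-5-(2,2-dimethyl-1,3-dioxan-5-yl)-4-(hydroxymethyl)-2-oxocyclopentane-1-carboxylate F2, which is silylated (TBSCl, imidazole, DMF) to ethyl (1R,4R,5R)-4-[(tert-butyldimethylsilyl)oxymethyl]-5-(2,2-dimethyl-1,3-dioxan-5-yl)-2-oxocyclopentane-1-carboxylate F3. The β-keto ester dianion (LiN(i-Pr)2, 2.2 equiv, THF, −78 to 0 °C) is methylated with MeI at the γ-carbon, anti to the neighbouring silyloxymethyl group, to give ethyl (1R,3R,4S,5R)-4-[(tert-butyldimethylsilyl)oxymethyl]-5-(2,2-dimethyl-1,3-dioxan-5-yl)-3-methyl-2-oxocyclopentane-1-carboxylate F4. Krapcho dealkoxycarbonylation (LiCl, wet DMSO, 140 °C) gives (2R,3S,4R)-3-[(tert-butyldimethylsilyl)oxymethyl]-4-(2,2-dimethyl-1,3-dioxan-5-yl)-2-methylcyclopentan-1-one F5. Reduction as in step 10 gives (1R,2R,3S,4R)-3-[(tert-butyldimethylsilyl)oxymethyl]-4-(2,2-dimethyl-1,3-dioxan-5-yl)-2-methylcyclopentan-1-ol F6, and Bu4NF in THF removes the silyl group to rejoin the route at 18.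

2. Step 10. Facial control at the ring ketone may be poor, with hydride entering anti to the adjacent methyl group against the reagent. Fallback, setting out from 17 and returning at 19: LiBH(s-Bu)3 (THF, −78 °C) should reduce both carbonyl groups and deliver hydride to the ketone anti to the methyl group, giving the epimeric diol (1S,2R,3S,4R)-4-(2,2-dimethyl-1,3-dioxan-5-yl)-3-(hydroxymethyl)-2-methylcyclopentan-1-ol F7. A double Mitsunobu esterification of this diol with acid 6 (PPh3, diisopropyl azodicarboxylate, toluene, 0 °C to rt) esterifies the primary alcohol and inverts the secondary carbinol, which rejoins the route at 19.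

3. Step 3. The Wittig reaction may give poor control of alkene geometry, or the basic ylide may enolise the ketone and open the acetonide by β-elimination. Fallback, setting out from 4 and returning at 5: lithiated ethyldiphenylphosphine oxide (Ph2P(O)Et, n-BuLi, THF, −78 °C) adds to the ketone, and the adduct methyl 2-[(3aR,4S,5S,6aR)-4-[(1S)-1-(diphenylphosphoryl)ethyl]-4-hydroxy-2,2-dimethyltetrahydro-3aH-cyclopenta[d][1,3]dioxol-5-yl]acetate F8 is separated from its diastereomers by chromatography. Stereospecific syn-elimination of diphenylphosphinate (NaH, DMF, rt to 50 °C; Horner–Wittig) should then give only the E-alkene, which rejoins the route at 5.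

**Further compounds**
F1 | step 8 | ethyl (1R,4R,5S)-5-(2,2-dimethyl-1,3-dioxan-5-yl)-4-formyl-2-oxocyclopentane-1-carboxylate | O=C[C@@H]1CC(=O)[C@H](C(=O)OCC)[C@H]1C2COC(C)(C)OC2
F2 | step 8 | ethyl (1R,4R,5R)-5-(2,2-dimethyl-1,3-dioxan-5-yl)-4-(hydroxymethyl)-2-oxocyclopentane-1-carboxylate | OC[C@@H]1CC(=O)[C@H](C(=O)OCC)[C@H]1C2COC(C)(C)OC2
F3 | step 8 | ethyl (1R,4R,5R)-4-[(tert-butyldimethylsilyl)oxymethyl]-5-(2,2-dimethyl-1,3-dioxan-5-yl)-2-oxocyclopentane-1-carboxylate | CC(C)(C)[Si](C)(C)OC[C@@H]1CC(=O)[C@H](C(=O)OCC)[C@H]1C2COC(C)(C)OC2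
F4 | step 8 | ethyl (1R,3R,4S,5R)-4-[(tert-butyldimethylsilyl)oxymethyl]-5-(2,2-dimethyl-1,3-dioxan-5-yl)-3-methyl-2-oxocyclopentane-1-carboxylate | CC(C)(C)[Si](C)(C)OC[C@@H]1[C@@H](C)C(=O)[C@H](C(=O)OCC)[C@H]1C2COC(C)(C)OC2
F5 | step 8 | (2R,3S,4R)-3-[(tert-butyldimethylsilyl)oxymethyl]-4-(2,2-dimethyl-1,3-dioxan-5-yl)-2-methylcyclopentan-1-one | CC(C)(C)[Si](C)(C)OC[C@@H]1[C@@H](C)C(=O)C[C@H]1C2COC(C)(C)OC2
F6 | step 8 | (1R,2R,3S,4R)-3-[(tert-butyldimethylsilyl)oxymethyl]-4-(2,2-dimethyl-1,3-dioxan-5-yl)-2-methylcyclopentan-1-ol | CC(C)(C)[Si](C)(C)OC[C@@H]1[C@@H](C)[C@H](O)C[C@H]1C2COC(C)(C)OC2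
F7 | step 10 | (1S,2R,3S,4R)-4-(2,2-dimethyl-1,3-dioxan-5-yl)-3-(hydroxymethyl)-2-methylcyclopentan-1-ol | OC[C@@H]1[C@@H](C)[C@@H](O)C[C@H]1C2COC(C)(C)OC2
F8 | step 3 | methyl 2-[(3aR,4S,5S,6aR)-4-[(1S)-1-(diphenylphosphoryl)ethyl]-4-hydroxy-2,2-dimethyltetrahydro-3aH-cyclopenta[d][1,3]dioxol-5-yl]acetate | COC(=O)C[C@@H]1C[C@H]2OC(C)(C)O[C@H]2[C@]1(O)[C@H](C)P(=O)(c1ccccc1)c1ccccc1
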